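**Retrosynthetic overview**
1. The butenolide is closed last, on the carbonyl carbon of a malic-acid-derived dioxolanone: one-flask LiCH2Cl homologation, phosphonoacetate displacement and intramolecular HWE (new annulation).
2. C14–C15 is the fragment-joining bond: Ni-electrocatalytic decarboxylative sp2–sp3 coupling of a (Z)-alkenyl iodide with the redox-active ester of D-malic acid acetonide, which brings C16 in as bought.
3. C12–C13 and the C13=C14 geometry come from Cu-catalysed anti-carbomagnesiation of propargyl alcohol with the homodrimenyl Grignard reagent, quenched with iodine.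
4. The decalin with C5 and C10 is (+)-sclareolide: acid opening/dehydration to the Δ8(9) ester, reduction, bromination.
5. Ring order: decalin bought intact → dioxolanone (temporary ring on malic acid) → butenolide closed in the final step.

Assumption: labdane-type atom labels are used (C11, C12 = the two CH2 next to the decalin; C13=C14 = side-chain alkene with CH2OH on C13; C15 = CH2; C16 = carbinol carbon; Cα, Cβ, Cγ = butenolide CH, quaternary C and OCH2). Dec = (4aS,8aS)-2,5,5,8a-tetramethyl-3,4,4a,5,6,7,8,8a-octahydronaphthalen-1-yl (trans-decalin, ring-fusion methyl β, ring-fusion H α, ring alkene C1=C2).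

**Step 1**
Reactants: 1 (+)-sclareolide
Product: 2 methyl 2-Dec-acetate
Conditions: conc. H2SO4, MeOH, reflux; AgNO3–SiO2 chromatography
Reagents that add atoms: methanol (CO)
Why: Acid-catalysed lactone methanolysis and E1 dehydration of the C8 tertiary alcohol under thermodynamic control (Fischer esterification/olefin isomerisation) should favour the tetrasubstituted Δ8(9) β,γ-unsaturated ester, with minor Δ7 and exocyclic isomers removed on silver nitrate silica; this deletes the C8 and C9 stereocentres the target lacks and leaves C5 and C10 untouched.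

**Step 2**
Reactants: 2 methyl 2-Dec-acetate
Product: 3 2-Dec-ethanol
Conditions: LiAlH4, THF, 0 °C to rt; Fieser work-up
Reagents that add atoms: none
Why: Standard LiAlH4 ester reduction; the unconjugated tetrasubstituted alkene is inert to hydride.

**Step 3**
Reactants: 3 2-Dec-ethanol
Product: 4 2-Dec-ethyl bromide
Conditions: CBr4, PPh3, CH2Cl2, 0 °C
Reagents that add atoms: carbon tetrabromide (BrC(Br)(Br)Br)
Why: Appel reaction, an SN2 displacement at the primary carbon with no cationic intermediate, so the ring alkene neither migrates nor cyclises.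

**Step 4**
Reactants: 4 2-Dec-ethyl bromide; 5 propargyl alcohol
Product: 9 (Z)-2-(iodomethylidene)-4-Dec-butan-1-ol, via 2-Dec-ethylmagnesium bromide 6 (not isolated), via bromomagnesium prop-2-yn-1-olate 7 (not isolated), via cyclic alkenylmagnesium alkoxide 8 (not isolated)
Conditions: (i) 4, Mg, THF, 45 °C; (ii) 5 (1.5 equiv), EtMgBr (1.5 equiv), THF, 0 °C; (iii) combine, CuI (10 mol%), THF–Et2O, rt, 16 h; (iv) I2, −40 to 0 °C; aq. Na2S2O3/NH4Cl
Reagents that add atoms: iodine (II)
Why: Duboudin-type Cu-catalysed anti-carbomagnesiation of the propargylic magnesium alkoxide puts the alkyl group on the internal alkyne carbon and magnesium on the terminal carbon, held cis to CH2O in a five-membered chelate, so iodinolysis with retention gives only the Z-iodide, which is the C13=C14 geometry of the target.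

**Step 5**
Reactants: 10 D-malic acid
Product: 11 2-[(4R)-2,2-dimethyl-5-oxo-1,3-dioxolan-4-yl]acetic acid
Conditions: Me2C(OMe)2, p-TsOH·H2O (cat.), rt
Reagents that add atoms: 2,2-dimethoxypropane (COC(C)(C)OC)
Why: Acid-catalysed transacetalisation closes the five-membered dioxolanone on the α-hydroxy acid and leaves the β-carboxyl free; no bond at the stereocentre is touched, so the bought (R) centre becomes C16.

**Step 6**
Reactants: 9 (Z)-2-(iodomethylidene)-4-Dec-butan-1-ol; 11 2-[(4R)-2,2-dimethyl-5-oxo-1,3-dioxolan-4-yl]acetic acid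
Product: 13 (5R)-5-[(2Z)-3-(hydroxymethyl)-5-Dec-pent-2-en-1-yl]-2,2-dimethyl-1,3-dioxolan-4-one, via N-acyloxyphthalimide ester 12 (not isolated)
Conditions: (i) 11 (1.6 equiv), N-hydroxyphthalimide, DIC, CH2Cl2, rt; evaporate; (ii) 9 (1.0 equiv), NiCl2·6H2O (20 mol%), 2,2'-bipyridine (20 mol%), AgNO3 (0.3 equiv), DMF, Mg(+)/RVC(−), undivided cell, constant current, 3 F/mol, rt
Reagents that add atoms: none
Why: Ni-electrocatalytic decarboxylative alkenylation (reductive cross-electrophile coupling): cathodic reduction fragments the redox-active ester to CO2 and the primary C15 radical, which is captured by the alkenyl–nickel species from stereoretentive oxidative addition of the Z-iodide, and reductive elimination forms C14–C15 with the alkene geometry kept and C16 (one carbon from the radical) untouched; the base-free medium should spare the dioxolanone and the free alcohol.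

**Step 7**
Reactants: 13 (5R)-5-[(2Z)-3-(hydroxymethyl)-5-Dec-pent-2-en-1-yl]-2,2-dimethyl-1,3-dioxolan-4-one
Product: 16 4-[(1R,3Z)-1-hydroxy-4-(hydroxymethyl)-6-Dec-hex-3-en-1-yl]furan-2(5H)-one, via chloromethyl ketone 14 (not isolated), via keto phosphonoacetate 15 (not isolated)
Conditions: (i) ICH2Cl (4 equiv), MeLi·LiBr (3.8 equiv), THF, −78 °C; (ii) (EtO)2P(O)CH2CO2H (4 equiv), −78 °C to rt; (iii) evaporate, DMF, NaI (cat.), rt; (iv) LiCl, DBU, 0 °C
Reagents that add atoms: chloroiodomethane (ClCI); diethylphosphonoacetic acid (CCOP(=O)(OCC)CC(=O)O)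
Why: Proposed new method: homologative butenolide annulation of a 1,3-dioxolan-4-one, in which LiCH2Cl should add only once to the lactone carbonyl because the adduct is a cyclic lithium hemiketal that is stable at −78 °C (Weinreb-like), protonation by the phosphonoacetic acid releases acetone and the α-chloro α′-hydroxy ketone together with the carboxylate that displaces chloride (SN2 at an α-halo ketone), and Masamune–Roush intramolecular HWE then closes the five-membered ring (Cβ–Cγ and Cα=Cβ) faster than acyl shift or enolisation so that C16 keeps its configuration; the closest known reaction types are the LiCH2Cl homologation of esters and Weinreb amides to chloromethyl ketones and the α-halo ketone/phosphonoacetate butenolide synthesis.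

**Compound list**
1 | (+)-sclareolide, (3aR,5aS,9aS,9bR)-3a,6,6,9a-tetramethyldecahydronaphtho[2,1-b]furan-2(1H)-one | O=C1C[C@@H]2[C@@]3(C)CCCC(C)(C)[C@@H]3CC[C@@]2(C)O1 | starting material
2 | methyl 2-Dec-acetate | CC1=C(CC(=O)OC)[C@@]2(C)CCCC(C)(C)[C@@H]2CC1 | intermediate
3 | 2-Dec-ethanol | CC1=C(CCO)[C@@]2(C)CCCC(C)(C)[C@@H]2CC1 | intermediate
4 | 2-Dec-ethyl bromide | CC1=C(CCBr)[C@@]2(C)CCCC(C)(C)[C@@H]2CC1 | intermediate
5 | propargyl alcohol | C#CCO | starting material
6 | 2-Dec-ethylmagnesium bromide | CC1=C(CC[Mg]Br)[C@@]2(C)CCCC(C)(C)[C@@H]2CC1 | intermediate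
7 | bromomagnesium prop-2-yn-1-olate | C#CCO[Mg]Br | intermediate
8 | cyclic alkenylmagnesium alkoxide, 4-(2-Dec-ethyl)-2,5-dihydro-1,2-oxamagnesole (ring Mg–O–CH2–C=CH) | CC1=C(CCC3=C[Mg]OC3)[C@@]2(C)CCCC(C)(C)[C@@H]2CC1 | intermediate
9 | (Z)-2-(iodomethylidene)-4-Dec-butan-1-ol (I cis to CH2OH) | CC1=C(CC/C(=C/I)CO)[C@@]2(C)CCCC(C)(C)[C@@H]2CC1 | intermediate
10 | D-malic acid, (R)-2-hydroxybutanedioic acid | OC(=O)C[C@@H](O)C(=O)O | starting material
11 | 2-[(4R)-2,2-dimethyl-5-oxo-1,3-dioxolan-4-yl]acetic acid | OC(=O)C[C@@H]1C(=O)OC(C)(C)O1 | intermediate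
12 | 1,3-dioxoisoindolin-2-yl 2-[(4R)-2,2-dimethyl-5-oxo-1,3-dioxolan-4-yl]acetate | O=C(C[C@@H]1C(=O)OC(C)(C)O1)ON1C(=O)c2ccccc2C1=O | intermediate
13 | (5R)-5-[(2Z)-3-(hydroxymethyl)-5-Dec-pent-2-en-1-yl]-2,2-dimethyl-1,3-dioxolan-4-one | CC1=C(CC/C(=C/C[C@@H]3C(=O)OC(C)(C)O3)CO)[C@@]2(C)CCCC(C)(C)[C@@H]2CC1 | intermediate
14 | (3R,5Z)-1-chloro-3-hydroxy-6-(hydroxymethyl)-8-Dec-oct-5-en-2-one | CC1=C(CC/C(=C/C[C@@H](O)C(=O)CCl)CO)[C@@]2(C)CCCC(C)(C)[C@@H]2CC1 | intermediate
15 | (3R,5Z)-3-hydroxy-6-(hydroxymethyl)-2-oxo-8-Dec-oct-5-en-1-yl 2-(diethoxyphosphoryl)acetate | CC1=C(CC/C(=C/C[C@@H](O)C(=O)COC(=O)CP(=O)(OCC)OCC)CO)[C@@]2(C)CCCC(C)(C)[C@@H]2CC1 | intermediate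
16 | 4-[(1R,3Z)-1-hydroxy-4-(hydroxymethyl)-6-Dec-hex-3-en-1-yl]furan-2(5H)-one (CNP0224983.2) | CC1=C(CC/C(=C/C[C@@H](O)C2=CC(=O)OC2)CO)[C@@]2(C)CCCC(C)(C)[C@@H]2CC1 | target

**Step count and risks**
Total steps: 7 (6 if catalogue compound 11 is bought). Longest linear sequence: 6 (steps 1, 2, 3, 4, 6, 7).

Step 7 (the new annulation) is the most likely to fail. The tetrahedral adduct may collapse early and take up a second carbenoid. The free C16 hydroxyl may take over the phosphonoacetyl group before the HWE closure, which would give the regioisomeric butenolide. The α-ketol may epimerise at C16. If the cis allylic alkoxide first lactonises onto the dioxolanone, the resulting seven-membered lactone should still give 14 with the carbenoid, so that path is self-correcting. The fallback uses known chemistry, sets out from 13 and comes back at 16. The dioxolanone is opened with MeNH(OMe)·HCl/i-PrMgCl to the hydroxy Weinreb amide F1. Both hydroxyls are silylated (TBSCl, imidazole) to the bis-TBS ether F2. ICH2Cl/MeLi·LiBr at −78 °C converts the Weinreb amide into the chloromethyl ketone F3. Potassium diethylphosphonoacetate in DMF displaces chloride to give the keto phosphonoacetate F4, which closes under K2CO3/18-crown-6 by intramolecular HWE to the bis-TBS butenolide F5. HF·pyridine removes both silyl groups to give 16.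

Step 6 may fail because the primary radical carries a β-oxygen, the Z-iodide is hindered by the cis CH2OH, and protodeiodination or ester homocoupling can compete. The fallback replaces the electroreductive coupling of two electrophiles by a preformed alkenyl nucleophile; it sets out from 9 and comes back at 13. Compound 9 is silylated to the TBS ether F6. Iodine–lithium exchange with t-BuLi followed by ZnCl2 gives the alkenylzinc chloride F7 with retention of geometry. Ni(acac)2/2,2'-bipyridine-catalysed decarboxylative alkenylation with isolated ester 12 gives the coupled TBS ether F8. HF·pyridine returns 13.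

Step 4 may fail through Wurtz coupling during Grignard formation, deprotonation of the alkyne C–H instead of addition, or low conversion with a bulky primary Grignard reagent. The fallback builds the same iodide by alkyne silylformylation; it sets out from 4 and comes back at 9. Bromide 4 alkylates lithium acetylide–ethylenediamine in DMSO to give the terminal alkyne F9. Rh-catalysed silylformylation (PhMe2SiH, CO 1 atm, Rh2(pfb)4, CH2Cl2, 0 °C) puts the formyl group on the internal carbon and silicon cis to it, giving the (Z)-β-silyl enal F10. Luche reduction (NaBH4, CeCl3, MeOH) gives the silyl allylic alcohol F11. Iododesilylation with NIS in (CF3)2CHOH at 0 °C, with retention, gives 9.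

**Further compounds**
F1 | step 7 | (2R,4Z)-2-hydroxy-5-(hydroxymethyl)-N-methoxy-N-methyl-7-Dec-hept-4-enamide | CC1=C(CC/C(=C/C[C@@H](O)C(=O)N(C)OC)CO)[C@@]2(C)CCCC(C)(C)[C@@H]2CC1
F2 | step 7 | (2R,4Z)-2-(tert-butyldimethylsilyloxy)-5-[(tert-butyldimethylsilyloxy)methyl]-N-methoxy-N-methyl-7-Dec-hept-4-enamide | CC1=C(CC/C(=C/C[C@@H](O[Si](C)(C)C(C)(C)C)C(=O)N(C)OC)CO[Si](C)(C)C(C)(C)C)[C@@]2(C)CCCC(C)(C)[C@@H]2CC1
F3 | step 7 | (3R,5Z)-3-(tert-butyldimethylsilyloxy)-6-[(tert-butyldimethylsilyloxy)methyl]-1-chloro-8-Dec-oct-5-en-2-one | CC1=C(CC/C(=C/C[C@@H](O[Si](C)(C)C(C)(C)C)C(=O)CCl)CO[Si](C)(C)C(C)(C)C)[C@@]2(C)CCCC(C)(C)[C@@H]2CC1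
F4 | step 7 | (3R,5Z)-3-(tert-butyldimethylsilyloxy)-6-[(tert-butyldimethylsilyloxy)methyl]-2-oxo-8-Dec-oct-5-en-1-yl 2-(diethoxyphosphoryl)acetate | CC1=C(CC/C(=C/C[C@@H](O[Si](C)(C)C(C)(C)C)C(=O)COC(=O)CP(=O)(OCC)OCC)CO[Si](C)(C)C(C)(C)C)[C@@]2(C)CCCC(C)(C)[C@@H]2CC1
F5 | step 7 | 4-[(1R,3Z)-1-(tert-butyldimethylsilyloxy)-4-[(tert-butyldimethylsilyloxy)methyl]-6-Dec-hex-3-en-1-yl]furan-2(5H)-one | CC1=C(CC/C(=C/C[C@@H](O[Si](C)(C)C(C)(C)C)C2=CC(=O)OC2)CO[Si](C)(C)C(C)(C)C)[C@@]2(C)CCCC(C)(C)[C@@H]2CC1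
F6 | step 6 | tert-butyl{[(Z)-2-(iodomethylidene)-4-Dec-butyl]oxy}dimethylsilane | CC1=C(CC/C(=C/I)CO[Si](C)(C)C(C)(C)C)[C@@]2(C)CCCC(C)(C)[C@@H]2CC1
F7 | step 6 | chloro{(Z)-2-[(tert-butyldimethylsilyloxy)methyl]-4-Dec-but-1-en-1-yl}zinc | CC1=C(CC/C(=C/[Zn]Cl)CO[Si](C)(C)C(C)(C)C)[C@@]2(C)CCCC(C)(C)[C@@H]2CC1
F8 | step 6 | (5R)-5-[(2Z)-3-[(tert-butyldimethylsilyloxy)methyl]-5-Dec-pent-2-en-1-yl]-2,2-dimethyl-1,3-dioxolan-4-one | CC1=C(CC/C(=C/C[C@@H]3C(=O)OC(C)(C)O3)CO[Si](C)(C)C(C)(C)C)[C@@]2(C)CCCC(C)(C)[C@@H]2CC1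
F9 | step 4 | 4-Dec-but-1-yne | CC1=C(CCC#C)[C@@]2(C)CCCC(C)(C)[C@@H]2CC1
F10 | step 4 | (Z)-2-[(dimethylphenylsilyl)methylidene]-4-Dec-butanal | CC1=C(CC/C(=C/[Si](C)(C)c3ccccc3)C=O)[C@@]2(C)CCCC(C)(C)[C@@H]2CC1
F11 | step 4 | (Z)-2-[(dimethylphenylsilyl)methylidene]-4-Dec-butan-1-ol | CC1=C(CC/C(=C/[Si](C)(C)c3ccccc3)CO)[C@@]2(C)CCCC(C)(C)[C@@H]2CC1
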